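## Retrosynthetic overview

- **Feature:** the oxane ring (O1′, C2′–C5′ and the spiro carbon C6′ = C8 of the 2-oxabicyclo[2.2.2]octane) is a reduced 2′,3′,5′-trimethyloxan-4′-one. It carries three equatorial methyl groups and an axial 4′-acetoxy group, and its spiro carbon sits at ketone level between quaternary C4 and C7(H)CH3.
- **26 ⇒ 23:** late protonation at C6 of a C5=C6 silyl enol ether, acetylation, and axial-selective reduction of the oxan-4′-one.
- **23 ⇒ 15 + 20:** C8–C5′ by Mukaiyama aldol and O1′–C2′ by 6-endo oxa-Michael closure, together a stepwise hetero-Diels–Alder reaction.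
- **15 ⇒ 13 ⇒ 6 + 7:** meso trione 13 is opened to 15 by removal of one enantiotopic proton; 13 comes from anti,anti hydroxy diester 6 and 2-bromopropanoyl bromide 7 by two C-acylations at one O-tethered α-carbon.
- **Ring order:** δ-lactone (step 5), carbocycle that completes the bicyclo[2.2.2] core (step 7), oxane (step 11).

Key step: step 11

**Locants.** Bicycle: C1 (O–CH), O2, C3 (lactone C=O), C4 (quaternary), C5, C6, C7, C8. Oxane: O1′, C2′ (O–CHCH3), C3′, C4′, C5′, C6′ = C8.

**Assumption.** The lithium amide enantiomer is taken to be the one that removes the C6–H of 13 as drawn. The sense of induction on this substrate has to be established, and both enantiomers of the amine are equally available.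

**Remarks.** Racemic compounds are drawn as one enantiomer. Compounds 15 and 21–25 are formal 2-pyranone cycloadducts and are kept at or below room temperature to avoid cycloreversion with loss of CO2.

## Route

Step 1
Reactants: 1 dimethyl 3-oxopentanedioate
Product: 2 dimethyl 3-hydroxypentanedioate
Conditions: NaBH4, MeOH, 0 °C
Reagents that add atoms: none
Why: Borohydride reduction of a ketone beside esters; the carbinol carbon is not yet a stereocentre, and reducing before methylating lets the hydroxyl group direct both later methylations.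

Step 2
Reactants: 2 dimethyl 3-hydroxypentanedioate
Product: 4 dimethyl (2S*,3S*)-3-hydroxy-2-methylpentanedioate (racemic anti isomer), via dilithium alkoxide-enolate 3 (not isolated)
Conditions: LiN(i-Pr)2 (2.2 equiv), THF, −78 → −20 °C; MeI, −78 → 0 °C; AcOH
Reagents that add atoms: iodomethane, CI
Why: Fráter–Seebach alkylation, in which the lithium-chelated alkoxide-enolate 3 takes iodomethane on the face away from the C3 side chain and so sets the 2,3-anti relation.

Step 3
Reactants: 4 dimethyl (2S*,3S*)-3-hydroxy-2-methylpentanedioate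
Product: 6 dimethyl (2R,3r,4S)-3-hydroxy-2,4-dimethylpentanedioate (meso anti,anti isomer), via dilithium alkoxide-enolate 5 (not isolated)
Conditions: LiN(i-Pr)2 (2.2 equiv), THF, −78 → −20 °C; MeI, −78 → 0 °C; AcOH
Reagents that add atoms: iodomethane, CI
Why: Second Fráter–Seebach alkylation, in which the base takes a proton of the unbranched C4H2 group and chelate 5 is again methylated anti to the C3 substituent, giving the meso anti,anti triad that places both methyl groups on the O2 side of the later bicycle.

Step 4
Reactants: 6 dimethyl (2R,3r,4S)-3-hydroxy-2,4-dimethylpentanedioate; 7 2-bromopropanoyl bromide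
Product: 8 dimethyl (2R*,4S*)-3-(2-bromopropanoyloxy)-2,4-dimethylpentanedioate (racemic at C–Br)
Conditions: pyridine, CH2Cl2, 0 °C
Reagents that add atoms: none
Why: O-acylation with an acyl bromide under a weak base; the α-bromine allows regiospecific enolate formation, because amide-base deprotonation of a plain propanoate would compete with removal of C2–H or C4–H and E1cB loss of the acyloxy group.

Step 5
Reactants: 8 dimethyl 3-(2-bromopropanoyloxy)-2,4-dimethylpentanedioate
Product: 10 methyl 2-(4-hydroxy-3,5-dimethyl-2-oxo-5,6-dihydro-2H-pyran-6-yl)propanoate (racemic; C5 methyl trans to the C6 side chain), via magnesium enolate 9 (not isolated)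
Conditions: t-BuMgCl, THF, 40 °C (slow addition of 8); 1 M HCl, 0 °C
Reagents that add atoms: none
Why: Bromine–magnesium exchange forms the enolate only at the acyl α-carbon (a Reformatsky-type entry into a Dieckmann condensation, known for 3-(2-bromoacyloxy) esters), and 9 is acylated by one of the two equivalent ester groups to close the δ-lactone, the product resting as its stabilised enolate so that the three stereocentres stay untouched.

Step 6
Reactants: 10 methyl 2-(4-hydroxy-3,5-dimethyl-2-oxo-5,6-dihydro-2H-pyran-6-yl)propanoate
Product: 11 2-(4-hydroxy-3,5-dimethyl-2-oxo-5,6-dihydro-2H-pyran-6-yl)propanoic acid (racemic)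
Conditions: LiOH, THF–H2O, 0 °C → rt; HCl to pH 2
Reagents that add atoms: lithium hydroxide, [Li+].[OH-]
Why: Saponification, in which the β-keto lactone sits as its enolate, shielding the lactone carbonyl and making the ring oxygen a poor leaving group, so that only the side-chain methyl ester is cleaved.

Step 7
Reactants: 11 2-(4-hydroxy-3,5-dimethyl-2-oxo-5,6-dihydro-2H-pyran-6-yl)propanoic acid
Product: 13 meso-(6R,7S)-4,6,7-trimethyl-2-oxabicyclo[2.2.2]octane-3,5,8-trione (both CH methyl groups on the O2 side), via acyl trifluoroacetate 12 (not isolated)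
Conditions: (CF3CO)2O, TfOH (10 mol %), CH2Cl2 (0.01 M), 0 °C; evaporation, short silica plug
Reagents that add atoms: none
Why: Acid-promoted intramolecular C-acylation of an enol by a mixed anhydride, the cyclodehydration type that turns 3-oxocyclohexylacetic acids into bicyclo[2.2.2]octane-2,6-diones; it replaces a second base-mediated Dieckmann closure, which fails because the product has no acidic C–H and alkoxide would cleave it again, while O-acylation would need a bridgehead C=C, the tether fixes quaternary C4, and the absence of base keeps C6 and C7 intact and avoids enolates next to C1–O2.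

Step 8
Reactants: 13 meso-4,6,7-trimethyl-2-oxabicyclo[2.2.2]octane-3,5,8-trione
Product: 15 (1R,4R,7S)-4,6,7-trimethyl-5-(triisopropylsilyloxy)-2-oxabicyclo[2.2.2]oct-5-ene-3,8-dione, via lithium enolate 14 (not isolated)
Conditions: C2-symmetric bis(1-phenylethyl)amine of the handedness that delivers 15, n-BuLi, LiCl, THF, −78 °C; add 13, −100 °C, 10 min; i-Pr3SiOTf, −100 → −78 °C; cold aq. NaHCO3
Reagents that add atoms: triisopropylsilyl trifluoromethanesulfonate, CC(C)[Si](OS(=O)(=O)C(F)(F)F)(C(C)C)C(C)C
Why: Enantioselective deprotonation of a meso ketone by a C2-symmetric chiral lithium amide followed by O-silylation, in which the base tells the enantiotopic C6–H and C7–H apart and so fixes the absolute configuration at C1, C4 and C7 in one event, the very low temperature and short ageing being chosen because 14 is a β-acyloxy enolate whose C1–O2 bond lies close to the π axis.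

Step 9
Reactants: 16 pentan-3-one; 17 acetaldehyde
Product: 19 (E)-4-methylhex-4-en-3-one, via aldol 18 (not isolated)
Conditions: H2SO4 (cat.), 16 in excess, 65 °C, slow addition of 17; distillation
Reagents that add atoms: none
Why: Acid-catalysed crossed aldol condensation as practised for 3-methylpent-3-en-2-one, in which the symmetrical ketone has only one kind of α-position and aldol 18 dehydrates to the more stable E-enone.

Step 10
Reactants: 19 (E)-4-methylhex-4-en-3-one
Product: 20 (2Z,4E)-4-methyl-3-(trimethylsilyloxy)hexa-2,4-diene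
Conditions: Me3SiOTf, Et3N, Et2O, 0 °C
Reagents that add atoms: trimethylsilyl trifluoromethanesulfonate, C[Si](C)(C)OS(=O)(=O)C(F)(F)F
Why: Soft enolisation with a silyl triflate and an amine takes the only α-CH2 group and gives mainly the Z enol silane, whose geometry is not carried into the product.

Step 11
Reactants: 15 (1R,4R,7S)-4,6,7-trimethyl-5-(triisopropylsilyloxy)-2-oxabicyclo[2.2.2]oct-5-ene-3,8-dione; 20 (2Z,4E)-4-methyl-3-(trimethylsilyloxy)hexa-2,4-diene
Product: 23 (1R,4S,7S,8R,2′R,3′R,5′S)-2′,3′,4,5′,6,7-hexamethyl-5-(triisopropylsilyloxy)spiro[2-oxabicyclo[2.2.2]oct-5-ene-8,6′-oxane]-3,4′-dione, via silylated aldol adduct 21 (not isolated), via cyclic trimethylsilyl enol ether 22 (not isolated)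
Conditions: Me3SiOTf (20 mol %), 2,6-di-tert-butyl-4-methylpyridine, CH2Cl2, −78 → −30 °C; aq. citric acid, THF, 0 °C; DBU (10 mol %), CH2Cl2, 0 °C → rt, short exposure
Reagents that add atoms: none
Why: Proposed new method: Me3SiOTf silylates the C8 ketone oxygen (an electron-poor carbonyl, since C4 carries two further acyl-type groups), C2 of diene 20 adds (Mukaiyama aldol, C8–C5′ bond) to give 21, and the tertiary silyl ether oxygen then closes onto the silyl-activated enone in a 6-endo-trig oxa-Michael addition (O1′–C2′ bond) that returns the silyl cation and leaves 22, so the sequence is a stepwise hetero-Diels–Alder reaction catalytic in silicon. The closest known reactions are the Lewis-acid aldol/oxa-Michael and formal hetero-Diels–Alder annulations of 2-silyloxydienes with aldehydes and activated ketones to oxan-4-ones, and an α-quaternary, α′-branched bridged ketone has not been used in them. C8 is set by attack from the face next to the flat C5=C6 bridge, anti to the C7 methyl group that covers the lactone-side face; C2′ is set in the chair-like closure, where an axial methyl group would be syn-diaxial to C7; C3′ (protonation of 22) and C5′ are α to the new ketone and are brought equatorial by enolisation with DBU, the chair being the one with quaternary C4 equatorial because the other chair drives C2′ and C4′ into the C4 methyl group. The C8–C4 bond is not protected by Bredt's rule, since its cleavage opens the bicycle and a model puts this σ bond only about 30° off the lactone π axis, so a free C8 alkoxide is avoided by keeping that oxygen on silicon until the ring is closed, and C5 is kept as an enol ether so that C4 could leave only as a simple ester enolate. The step needs reaction of the small trimethylsilyl enol ether in the presence of the tetrasubstituted triisopropylsilyl enol ether, and activation of the ketone without ionising the allylic C1–O2 bond, which the catalytic silyl triflate, the hindered pyridine and the low temperature are meant to secure.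

Step 12
Reactants: 23 spiro oxan-4′-one
Product: 24 (1R,4S,7S,8S,2′R,3′S,4′R,5′R)-4′-hydroxy-2′,3′,4,5′,6,7-hexamethyl-5-(triisopropylsilyloxy)spiro[2-oxabicyclo[2.2.2]oct-5-ene-8,6′-oxan]-3-one (axial alcohol)
Conditions: LiBH(s-Bu)3, THF, −78 °C; AcOH
Reagents that add atoms: none
Why: Bulky trialkylborohydride reduction, in which hydride comes along the equatorial trajectory because the axial one is closed by the axial C7 substituent on the spiro carbon, giving the axial 4′-alcohol while the lactone and silyl enol ether are inert at this temperature.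

Step 13
Reactants: 24 axial 4′-alcohol
Product: 25 4′-acetate of 24, (1R,4S,7S,8S,2′R,3′R,4′R,5′R)
Conditions: Ac2O, DMAP (cat.), pyridine, rt
Reagents that add atoms: acetic anhydride, CC(=O)OC(C)=O
Why: DMAP-catalysed acyl transfer to a hindered secondary alcohol, with no stereocentre affected because the only enolisable ketone is still masked.

Step 14
Reactants: 25 acetate
Product: 26 target, (1R,4S,6S,7S,8S,2′R,3′R,4′R,5′R)-2′,3′,4,5′,6,7-hexamethyl-3,5-dioxospiro[2-oxabicyclo[2.2.2]octane-8,6′-oxan]-4′-yl acetate
Conditions: HF·pyridine, THF, −20 → 0 °C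
Reagents that add atoms: none
Why: Protodesilylation of a silyl enol ether under acidic fluoride with kinetic protonation, in which C6 takes its proton from the open lactone-side face because C5′ and its methyl group cover the other face, so the C6 methyl group points to the spiro bridge as in the target, and the acidic medium avoids a free β-acyloxy enolate, E1cB opening and later epimerisation.

## Compound list

1 | dimethyl 3-oxopentanedioate | COC(=O)CC(=O)CC(=O)OC | starting material
2 | dimethyl 3-hydroxypentanedioate | COC(=O)CC(O)CC(=O)OC | intermediate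
3 | dilithium alkoxide-enolate of 2 (not isolated) | [Li+].[Li+].COC(=O)CC([O-])C=C([O-])OC | intermediate
4 | dimethyl (2S*,3S*)-3-hydroxy-2-methylpentanedioate, racemic, anti | COC(=O)[C@@H](C)[C@@H](O)CC(=O)OC | intermediate
5 | dilithium alkoxide-enolate of 4 (not isolated) | [Li+].[Li+].COC(=O)[C@@H](C)[C@@H]([O-])C=C([O-])OC | intermediate
6 | dimethyl (2R,3r,4S)-3-hydroxy-2,4-dimethylpentanedioate, meso, anti,anti | COC(=O)[C@@H](C)[C@@H](O)[C@@H](C)C(=O)OC | intermediate
7 | 2-bromopropanoyl bromide, racemic | CC(Br)C(Br)=O | starting material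
8 | dimethyl 3-(2-bromopropanoyloxy)-2,4-dimethylpentanedioate, anti,anti core, racemic at C–Br | COC(=O)[C@@H](C)[C@@H](OC(=O)C(C)Br)[C@@H](C)C(=O)OC | intermediate
9 | chloromagnesium enolate of the propanoyl ester (not isolated) | COC(=O)[C@@H](C)[C@@H](OC(=CC)O[Mg]Cl)[C@@H](C)C(=O)OC | intermediate
10 | methyl 2-(4-hydroxy-3,5-dimethyl-2-oxo-5,6-dihydro-2H-pyran-6-yl)propanoate, racemic | COC(=O)[C@@H](C)[C@H]1OC(=O)C(C)=C(O)[C@@H]1C | intermediate
11 | 2-(4-hydroxy-3,5-dimethyl-2-oxo-5,6-dihydro-2H-pyran-6-yl)propanoic acid, racemic | OC(=O)[C@@H](C)[C@H]1OC(=O)C(C)=C(O)[C@@H]1C | intermediate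
12 | mixed anhydride of 11 and trifluoroacetic acid (not isolated) | FC(F)(F)C(=O)OC(=O)[C@@H](C)[C@H]1OC(=O)C(C)=C(O)[C@@H]1C | intermediate
13 | meso-(6R,7S)-4,6,7-trimethyl-2-oxabicyclo[2.2.2]octane-3,5,8-trione | O=C2[C@@H](C)[C@H]1OC(=O)[C@]2(C)C(=O)[C@@H]1C | intermediate
14 | lithium C5–C6 enolate of 13 (not isolated) | [Li+].O=C2[C@@H](C)[C@H]1OC(=O)[C@]2(C)C([O-])=C1C | intermediate
15 | (1R,4R,7S)-4,6,7-trimethyl-5-(triisopropylsilyloxy)-2-oxabicyclo[2.2.2]oct-5-ene-3,8-dione | O=C2[C@@H](C)[C@H]1OC(=O)[C@]2(C)C(O[Si](C(C)C)(C(C)C)C(C)C)=C1C | intermediate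
16 | pentan-3-one | CCC(=O)CC | starting material
17 | acetaldehyde | CC=O | starting material
18 | 5-hydroxy-4-methylhexan-3-one, diastereomer mixture (not isolated) | CCC(=O)C(C)C(C)O | intermediate
19 | (E)-4-methylhex-4-en-3-one | CCC(=O)/C(C)=C/C | intermediate
20 | (2Z,4E)-4-methyl-3-(trimethylsilyloxy)hexa-2,4-diene | C/C=C(C)/C(O[Si](C)(C)C)=C/C | intermediate
21 | C8 trimethylsilyl ether of the aldol adduct, C5′ epimers (not isolated) | C/C=C(C)/C(=O)C(C)[C@]2(O[Si](C)(C)C)[C@@H](C)[C@H]1OC(=O)[C@]2(C)C(O[Si](C(C)C)(C(C)C)C(C)C)=C1C | intermediate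
22 | spiro 4′-(trimethylsilyloxy)-dihydropyran, C5′ epimers (not isolated) | C[Si](C)(C)OC1=C(C)[C@@H](C)O[C@@]2(C1C)[C@@H](C)[C@H]1OC(=O)[C@]2(C)C(O[Si](C(C)C)(C(C)C)C(C)C)=C1C | intermediate
23 | spiro oxan-4′-one, three methyl groups equatorial, O1′ syn to the C7 methyl group | O=C1[C@H](C)[C@@H](C)O[C@@]2([C@@H]1C)[C@@H](C)[C@H]1OC(=O)[C@]2(C)C(O[Si](C(C)C)(C(C)C)C(C)C)=C1C | intermediate
24 | axial 4′-alcohol | O[C@@H]1[C@H](C)[C@@H](C)O[C@@]2([C@@H]1C)[C@@H](C)[C@H]1OC(=O)[C@]2(C)C(O[Si](C(C)C)(C(C)C)C(C)C)=C1C | intermediate
25 | axial 4′-acetate | CC(=O)O[C@@H]1[C@H](C)[C@@H](C)O[C@@]2([C@@H]1C)[C@@H](C)[C@H]1OC(=O)[C@]2(C)C(O[Si](C(C)C)(C(C)C)C(C)C)=C1C | intermediate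
26 | CNP0257416.1 | CC(=O)O[C@@H]1[C@H](C)[C@@H](C)O[C@@]2([C@@H]1C)[C@@H](C)[C@H]1OC(=O)[C@]2(C)C(=O)[C@H]1C | target

## Step count and risks

Total steps: 14. Longest linear sequence: 12 (steps 1–8 and 11–14).

**1. Step 11 (key step).**
- *What may go wrong:* C–C bond formation may stall at the very hindered carbonyl. The allylic C1–O2 bond may ionise under the silyl Lewis acid, with capture of the diene at C1. Face selection at C8 may be poor, or C5′ may not settle fully.
- *Fallback:* the C8–C5′ bond is made with a weakly basic metal enolate instead of an activated ketone. It sets out from 20 and 15.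
  - N-bromosuccinimide in THF at −78 °C turns 20 into (E)-2-bromo-4-methylhex-4-en-3-one F1.
  - Activated zinc in THF adds F1 to the C8 ketone of 15 (Reformatsky reaction) to give the tertiary β-hydroxy enone F2.
  - Catalytic camphorsulfonic acid in CH2Cl2 at 0 °C closes F2 by intramolecular oxa-Michael addition. The same short DBU treatment brings the sequence back to the route at 23.

**2. Step 8.**
- *What may go wrong:* the lactone carboxylate may be lost from the β-acyloxy enolate by β-elimination before silylation, leading on to decarboxylation and aromatisation. Discrimination of the two enantiotopic protons may also be insufficient.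
- *Fallback:* it avoids any enolate and sets out from 13.
  - Desymmetrising mono-reduction is a reaction type known for 2,2-disubstituted 1,3-diketones and for bicyclo[2.2.2]octane-2,6-diones. The appropriate enantiomer of the B-methyl oxazaborolidine (CBS) catalyst with BH3·SMe2 gives the 8-hydroxy-3,5-dione F3, whose carbinol configuration is of no consequence.
  - Et3SiOTf and 2,6-lutidine give the triethylsilyl ether F4.
  - Soft enolisation of the remaining ketone with i-Pr3SiOTf and Et3N gives the silyl enol ether F5.
  - Pyridine-buffered HF·pyridine at 0 °C removes only the triethylsilyl group to give the alcohol F6.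
  - Dess–Martin periodinane returns to the route at 15.

**3. Step 7.**
- *What may go wrong:* intermolecular O-acylation and oligomerisation may take over from ring closure. Acid-induced enolisation may erode the C6 and C7 configurations or open the lactone.
- *Fallback:* the C4–C8 bond is formed at aldehyde level. It sets out from 11.
  - EtSH, N,N′-dicyclohexylcarbodiimide and catalytic DMAP give the S-ethyl thioester F7.
  - Et3SiH and palladium on carbon (Fukuyama reduction) give the aldehyde F8.
  - F8 closes by intramolecular aldol addition of the β-keto lactone enol (catalytic camphorsulfonic acid, CH2Cl2) to the bicyclic 8-hydroxy-3,5-dione F9, obtained racemic and as carbinol epimers.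
  - Dess–Martin periodinane returns to the route at 13.

## Further compounds

F1 | step 11 | (E)-2-bromo-4-methylhex-4-en-3-one, racemic | C/C=C(C)/C(=O)C(C)Br
F2 | step 11 | tertiary β-hydroxy enone from 15 (free C8–OH, C5′ epimers) | C/C=C(C)/C(=O)C(C)[C@]2(O)[C@@H](C)[C@H]1OC(=O)[C@]2(C)C(O[Si](C(C)C)(C(C)C)C(C)C)=C1C
F3 | step 8 | 8-hydroxy-4,6,7-trimethyl-2-oxabicyclo[2.2.2]octane-3,5-dione, single enantiomer | O[C@H]2[C@@H](C)[C@H]1OC(=O)[C@]2(C)C(=O)[C@@H]1C
F4 | step 8 | 8-triethylsilyl ether of F3 | CC[Si](CC)(CC)O[C@H]2[C@@H](C)[C@H]1OC(=O)[C@]2(C)C(=O)[C@@H]1C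
F5 | step 8 | 8-(triethylsilyloxy)-5-(triisopropylsilyloxy)-4,6,7-trimethyl-2-oxabicyclo[2.2.2]oct-5-en-3-one | CC[Si](CC)(CC)O[C@H]2[C@@H](C)[C@H]1OC(=O)[C@]2(C)C(O[Si](C(C)C)(C(C)C)C(C)C)=C1C
F6 | step 8 | 8-hydroxy-5-(triisopropylsilyloxy)-4,6,7-trimethyl-2-oxabicyclo[2.2.2]oct-5-en-3-one | O[C@H]2[C@@H](C)[C@H]1OC(=O)[C@]2(C)C(O[Si](C(C)C)(C(C)C)C(C)C)=C1C
F7 | step 7 | S-ethyl thioester of 11, racemic | CCSC(=O)[C@@H](C)[C@H]1OC(=O)C(C)=C(O)[C@@H]1C
F8 | step 7 | 2-(4-hydroxy-3,5-dimethyl-2-oxo-5,6-dihydro-2H-pyran-6-yl)propanal, racemic | O=C[C@@H](C)[C@H]1OC(=O)C(C)=C(O)[C@@H]1C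
F9 | step 7 | 8-hydroxy-4,6,7-trimethyl-2-oxabicyclo[2.2.2]octane-3,5-dione, racemic, carbinol epimers | OC2[C@@H](C)[C@H]1OC(=O)[C@]2(C)C(=O)[C@@H]1C
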